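The hexamer is cut inside ring D and not at an ether bond. On ring D the ether oxygen to C6 of ring C sits at D1, opposite the ether oxygen to E1 at D4, while D3 and D5 bear hydroxyls and D2 and D6 hydrogen. This array arises when an aryl ethynyl ether (supplying D1, D2) is heated with a 4-aryloxy-3-ethoxycyclobutenone (supplying D3 to D6). One thermal step thus makes D2–D3, D1–D6 and D3–D4, closes ring D and joins the ABC trimer to the EF dimer with no coupling at a crowded oxygen. Both partners come from Ullmann and Baeyer–Villiger steps on bromobenzaldehydes; BBr3 then frees all sixteen hydroxyls.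

Key step: step 12

Remark on numbering: rings are lettered A to F from the 2,4,6-trihydroxyphenoxy end; C1 bears the oxygen to ring B and C6 the oxygen to ring D; D1 bears the oxygen to ring C and D4 the oxygen to ring E; E1 bears the oxygen to ring D and E6 the oxygen to ring F.
Remark on stereochemistry: the target is achiral; cyclobutenone 27 is racemic and its single stereocenter disappears when ring D becomes aromatic.
Assumption: 4-bromo-2,6-dimethoxybenzaldehyde (2), 5-bromo-1,2,3-trimethoxybenzene (6) and 2-bromo-3,4,5-trimethoxybenzaldehyde (18) are taken as catalogue compounds.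
Remark on design: the six carbons of ring D come from three two-carbon units, 12 (D1, D2), 22 (D3, D4) and 24 (D5, D6); methyl ethers are used throughout because the D5 ethyl ether needs BBr3 in any case.

Step 1
Reactants: 1 2,4,6-trimethoxyphenol; 2 4-bromo-2,6-dimethoxybenzaldehyde
Product: 3 2,6-dimethoxy-4-(2,4,6-trimethoxyphenoxy)benzaldehyde (rings A and B)
Conditions: CuI (10 mol %), picolinic acid (20 mol %), K3PO4, DMSO, 90 °C
Reagents that add atoms: none
Why: Ullmann-type copper-catalysed diaryl ether coupling in its favourable pairing, a hindered phenoxide as nucleophile and an unhindered aryl bromide activated by the para formyl group.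

Step 2
Reactants: 3 AB aldehyde
Product: 5 2,6-dimethoxy-4-(2,4,6-trimethoxyphenoxy)phenol, via AB aryl formate 4 (not isolated)
Conditions: mCPBA, CH2Cl2, 0 °C → rt; NaHCO3 wash; then K2CO3 (cat.), MeOH, rt
Reagents that add atoms: mCPBA, O=C(OO)c1cccc(Cl)c1
Why: Baeyer–Villiger (Dakin-type) oxidation in which the electron-rich aryl group flanked by two methoxyls migrates in preference to hydrogen, the formate being methanolysed only after the peracid is gone so that the free phenol never meets the oxidant.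

Step 3
Reactants: 6 5-bromo-1,2,3-trimethoxybenzene
Product: 8 6-bromo-2,3,4-trimethoxybenzaldehyde, via α-chloro ether 7 (not isolated)
Conditions: Cl2CHOMe, TiCl4, CH2Cl2, −10 → 0 °C; then ice-water
Reagents that add atoms: dichloromethyl methyl ether, COC(Cl)Cl; water, O
Why: Rieche formylation of an activated arene whose two open positions are equivalent by symmetry, each ortho and para to a methoxyl, so that only one aldehyde can form once the α-chloro ether is hydrolysed.

Step 4
Reactants: 5 AB phenol; 8 6-bromo-2,3,4-trimethoxybenzaldehyde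
Product: 9 6-[2,6-dimethoxy-4-(2,4,6-trimethoxyphenoxy)phenoxy]-2,3,4-trimethoxybenzaldehyde (rings A, B and C; formyl group on C6)
Conditions: CuI (10 mol %), picolinic acid (20 mol %), K3PO4, DMSO, 90 °C
Reagents that add atoms: none
Why: Ullmann diaryl ether coupling with the hindered phenol again as nucleophile, the bromide having a single ortho substituent, a formyl group that activates the carbon–bromine bond and later becomes the C6 oxygen.

Step 5
Reactants: 9 ABC aldehyde
Product: 11 6-[2,6-dimethoxy-4-(2,4,6-trimethoxyphenoxy)phenoxy]-2,3,4-trimethoxyphenol, via ABC aryl formate 10 (not isolated)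
Conditions: mCPBA, CH2Cl2, 0 °C → rt; NaHCO3 wash; then K2CO3 (cat.), MeOH, rt
Reagents that add atoms: mCPBA, O=C(OO)c1cccc(Cl)c1
Why: Baeyer–Villiger oxidation with aryl migration from a benzaldehyde bearing ortho methoxy and ortho aryloxy donors, followed by methanolysis of the formate.

Step 6
Reactants: 11 ABC phenol; 12 trichloroethylene
Product: 13 1-{[(E)-1,2-dichloroethenyl]oxy}-2-[2,6-dimethoxy-4-(2,4,6-trimethoxyphenoxy)phenoxy]-4,5,6-trimethoxybenzene (dichlorovinyl ether on the C6 oxygen)
Conditions: K2CO3, DMF, 60 °C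
Reagents that add atoms: none
Why: Base-mediated anti addition of the phenoxide to dichloroacetylene formed in the flask from 12, the standard entry to 1,2-dichlorovinyl ethers, which tolerates the flanked C6 oxygen because the electrophile is small.

Step 7
Reactants: 13 ABC dichlorovinyl ether
Product: 16 1-[2,6-dimethoxy-4-(2,4,6-trimethoxyphenoxy)phenoxy]-2-(ethynyloxy)-3,4,5-trimethoxybenzene, via chloroethynyl ether 14 (not isolated), via lithium acetylide 15 (not isolated)
Conditions: n-BuLi (2.3 equiv), THF, −78 → −40 °C; then H2O, −78 °C; filtered through basic alumina, used at once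
Reagents that add atoms: none
Why: Dehydrochlorination to the chloroalkyne, chlorine–lithium exchange and protonation (the dichlorovinyl ether route to ynol ethers) should outrun ring lithiation at −78 °C, and the aryl ynol ether is taken on without storage.

Step 8
Reactants: 17 3,4,5-trimethoxyphenol; 18 2-bromo-3,4,5-trimethoxybenzaldehyde
Product: 19 3,4,5-trimethoxy-2-(3,4,5-trimethoxyphenoxy)benzaldehyde (rings E and F; formyl group on E1)
Conditions: CuI (10 mol %), picolinic acid (20 mol %), K3PO4, DMSO, 90 °C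
Reagents that add atoms: none
Why: Ullmann diaryl ether coupling of an unhindered phenoxide with an aryl bromide whose ortho carbonyl group assists displacement, as is established for 2-halo-3,4,5-trimethoxybenzoyl compounds.

Step 9
Reactants: 19 EF aldehyde
Product: 21 3,4,5-trimethoxy-2-(3,4,5-trimethoxyphenoxy)phenol, via EF aryl formate 20 (not isolated)
Conditions: mCPBA, CH2Cl2, 0 °C → rt; NaHCO3 wash; then K2CO3 (cat.), MeOH, rt
Reagents that add atoms: mCPBA, O=C(OO)c1cccc(Cl)c1
Why: Baeyer–Villiger oxidation with aryl migration, favoured by the para methoxyl and ortho aryloxy group, then methanolysis, turns the formyl carbon into the E1 hydroxyl.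

Step 10
Reactants: 21 EF phenol; 22 bromoacetic acid
Product: 23 2-[3,4,5-trimethoxy-2-(3,4,5-trimethoxyphenoxy)phenoxy]acetic acid
Conditions: NaH (2.5 equiv), THF/DMF, 0 → 60 °C; then 1 M HCl
Reagents that add atoms: none
Why: Williamson ether synthesis, the sodium phenoxide displacing bromide from sodium bromoacetate to give the aryloxyacetic acid in one operation.

Step 11
Reactants: 23 EF aryloxyacetic acid; 24 ethoxyacetylene
Product: 27 racemic 3-ethoxy-4-[3,4,5-trimethoxy-2-(3,4,5-trimethoxyphenoxy)phenoxy]cyclobut-2-en-1-one, via acid chloride 25 (not isolated), via aryloxyketene 26 (not isolated)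
Conditions: 1-chloro-N,N,2-trimethylprop-1-en-1-amine, CH2Cl2, 0 °C → rt; then 24 (3 equiv), Et3N (slow addition), 0 °C → rt
Reagents that add atoms: none
Why: Acid chloride formation under neutral conditions (no acid to trigger Friedel–Crafts closure onto the activated E2 position), dehydrochlorination to the ketene and ketene–ynol ether [2+2] cycloaddition, in which the nucleophilic CH carbon of 24 attacks the ketene carbonyl carbon so that ethoxy ends on C3 and aryloxy on C4, the C4 stereocenter forming racemic.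

Step 12
Reactants: 16 ABC aryl ethynyl ether; 27 EF cyclobutenone
Product: 32 3-ethoxy-5-{6-[2,6-dimethoxy-4-(2,4,6-trimethoxyphenoxy)phenoxy]-2,3,4-trimethoxyphenoxy}-2-[3,4,5-trimethoxy-2-(3,4,5-trimethoxyphenoxy)phenoxy]phenol (hexamer with free D3 hydroxyl), via vinylketene 28 (not isolated), via 2-vinylcyclobutenone 29 (not isolated), via dienylketene 30 (not isolated), via cyclohexadienone 31 (not isolated)
Conditions: 16 (1.0 equiv), 27 (1.3 equiv), PhMe, 80 → 110 °C, sealed tube, Ar; then K2CO3, MeOH, rt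
Reagents that add atoms: none
Why: Proposed new method: a 4-aryloxy-3-alkoxycyclobutenone and an aryl ethynyl ether have not been paired in this annulation, the closest known reaction type being the Danheiser benzannulation of cyclobutenones with alkoxyacetylenes, supported by the thermal ring opening of squarate-derived 4-hydroxy-3-alkoxycyclobutenones. Four-electron conrotatory opening of 27 with the aryloxy group turning outward should give vinylketene 28, whose carbonyl carbon is attacked by the nucleophilic terminal carbon of 16 to close 2-vinylcyclobutenone 29 in a [2+2] cycloaddition. Reversible four-electron opening of 29 gives dienylketene 30, and ring D is then closed by a thermal six-electron disrotatory electrocyclisation between the ketene carbon and the aryloxy-bearing terminus to give dienone 31, which enolises to phenol 32. No stereocenter is created, since the one at C4 of 27, carried into 31, is lost on aromatisation. The step needs regiocontrol in the ketene–alkyne cycloaddition, and the oxygen-polarised triple bond of 16 secures it, placing the ring C oxygen at D1 para to the ring E oxygen at D4; an aryl ynol ether also offers no hydrogen for retro-ene loss of a ketene on heating, and the basic methanol treatment returns any 32 that was acylated by 28.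

Step 13
Reactants: 32 hexamer phenol
Product: 33 target CNP0114537.0, 5-{6-[2,6-dihydroxy-4-(2,4,6-trihydroxyphenoxy)phenoxy]-2,3,4-trihydroxyphenoxy}-2-[3,4,5-trihydroxy-2-(3,4,5-trihydroxyphenoxy)phenoxy]benzene-1,3-diol
Conditions: BBr3 (40 equiv), CH2Cl2, −78 °C → rt, Ar; then MeOH, H2O; Sephadex LH-20 (MeOH), Ar
Reagents that add atoms: none
Why: Lewis acid dealkylation of aryl alkyl ethers with BBr3, bromide attacking the methyl and ethyl carbons of the boron-complexed ethers while the diaryl ether bonds stay intact, should free the fourteen methoxyls and the ethoxyl in one operation.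

Compound list
1 | 2,4,6-trimethoxyphenol | COc1cc(OC)c(O)c(OC)c1 | starting material
2 | 4-bromo-2,6-dimethoxybenzaldehyde | COc1cc(Br)cc(OC)c1C=O | starting material
3 | 2,6-dimethoxy-4-(2,4,6-trimethoxyphenoxy)benzaldehyde (AB aldehyde) | O=Cc1c(OC)cc(Oc2c(OC)cc(OC)cc2OC)cc1OC | intermediate
4 | 2,6-dimethoxy-4-(2,4,6-trimethoxyphenoxy)phenyl formate (AB aryl formate) | O=COc1c(OC)cc(Oc2c(OC)cc(OC)cc2OC)cc1OC | intermediate (not isolated)
5 | 2,6-dimethoxy-4-(2,4,6-trimethoxyphenoxy)phenol (AB phenol) | Oc1c(OC)cc(Oc2c(OC)cc(OC)cc2OC)cc1OC | intermediate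
6 | 5-bromo-1,2,3-trimethoxybenzene | COc1cc(Br)cc(OC)c1OC | starting material
7 | racemic 1-bromo-2-[chloro(methoxy)methyl]-3,4,5-trimethoxybenzene (α-chloro ether) | COC(Cl)c1c(Br)cc(OC)c(OC)c1OC | intermediate (not isolated)
8 | 6-bromo-2,3,4-trimethoxybenzaldehyde | O=Cc1c(Br)cc(OC)c(OC)c1OC | intermediate
9 | 6-[2,6-dimethoxy-4-(2,4,6-trimethoxyphenoxy)phenoxy]-2,3,4-trimethoxybenzaldehyde (ABC aldehyde) | O=Cc1c(OC)c(OC)c(OC)cc1Oc1c(OC)cc(Oc2c(OC)cc(OC)cc2OC)cc1OC | intermediate
10 | 6-[2,6-dimethoxy-4-(2,4,6-trimethoxyphenoxy)phenoxy]-2,3,4-trimethoxyphenyl formate (ABC aryl formate) | O=COc1c(OC)c(OC)c(OC)cc1Oc1c(OC)cc(Oc2c(OC)cc(OC)cc2OC)cc1OC | intermediate (not isolated)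
11 | 6-[2,6-dimethoxy-4-(2,4,6-trimethoxyphenoxy)phenoxy]-2,3,4-trimethoxyphenol (ABC phenol, free C6 hydroxyl) | Oc1c(OC)c(OC)c(OC)cc1Oc1c(OC)cc(Oc2c(OC)cc(OC)cc2OC)cc1OC | intermediate
12 | trichloroethylene | ClC=C(Cl)Cl | starting material
13 | (E)-1,2-dichlorovinyl ether of 11 | Cl/C=C(/Cl)Oc1c(OC)c(OC)c(OC)cc1Oc1c(OC)cc(Oc2c(OC)cc(OC)cc2OC)cc1OC | intermediate
14 | chloroethynyl ether of 11 | ClC#COc1c(OC)c(OC)c(OC)cc1Oc1c(OC)cc(Oc2c(OC)cc(OC)cc2OC)cc1OC | intermediate (not isolated)
15 | lithium acetylide of 16 | [Li]C#COc1c(OC)c(OC)c(OC)cc1Oc1c(OC)cc(Oc2c(OC)cc(OC)cc2OC)cc1OC | intermediate (not isolated)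
16 | 1-[2,6-dimethoxy-4-(2,4,6-trimethoxyphenoxy)phenoxy]-2-(ethynyloxy)-3,4,5-trimethoxybenzene (ABC aryl ethynyl ether) | C#COc1c(OC)c(OC)c(OC)cc1Oc1c(OC)cc(Oc2c(OC)cc(OC)cc2OC)cc1OC | intermediate
17 | 3,4,5-trimethoxyphenol | COc1cc(O)cc(OC)c1OC | starting material
18 | 2-bromo-3,4,5-trimethoxybenzaldehyde | O=Cc1cc(OC)c(OC)c(OC)c1Br | starting material
19 | 3,4,5-trimethoxy-2-(3,4,5-trimethoxyphenoxy)benzaldehyde (EF aldehyde) | O=Cc1cc(OC)c(OC)c(OC)c1Oc1cc(OC)c(OC)c(OC)c1 | intermediate
20 | 3,4,5-trimethoxy-2-(3,4,5-trimethoxyphenoxy)phenyl formate (EF aryl formate) | O=COc1cc(OC)c(OC)c(OC)c1Oc1cc(OC)c(OC)c(OC)c1 | intermediate (not isolated)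
21 | 3,4,5-trimethoxy-2-(3,4,5-trimethoxyphenoxy)phenol (EF phenol, free E1 hydroxyl) | Oc1cc(OC)c(OC)c(OC)c1Oc1cc(OC)c(OC)c(OC)c1 | intermediate
22 | bromoacetic acid | OC(=O)CBr | starting material
23 | 2-[3,4,5-trimethoxy-2-(3,4,5-trimethoxyphenoxy)phenoxy]acetic acid | OC(=O)COc1cc(OC)c(OC)c(OC)c1Oc1cc(OC)c(OC)c(OC)c1 | intermediate
24 | ethoxyacetylene | C#COCC | starting material
25 | 2-[3,4,5-trimethoxy-2-(3,4,5-trimethoxyphenoxy)phenoxy]acetyl chloride | ClC(=O)COc1cc(OC)c(OC)c(OC)c1Oc1cc(OC)c(OC)c(OC)c1 | intermediate (not isolated)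
26 | [3,4,5-trimethoxy-2-(3,4,5-trimethoxyphenoxy)phenoxy]ketene | O=C=COc1cc(OC)c(OC)c(OC)c1Oc1cc(OC)c(OC)c(OC)c1 | intermediate (not isolated)
27 | racemic 3-ethoxy-4-[3,4,5-trimethoxy-2-(3,4,5-trimethoxyphenoxy)phenoxy]cyclobut-2-en-1-one | CCOC1=CC(=O)C1Oc1cc(OC)c(OC)c(OC)c1Oc1cc(OC)c(OC)c(OC)c1 | intermediate
28 | (Z)-3-ethoxy-4-(EF aryloxy)buta-1,3-dien-1-one (vinylketene, aryloxy trans to the ketene carbon) | O=C=C/C(OCC)=C/Oc1cc(OC)c(OC)c(OC)c1Oc1cc(OC)c(OC)c(OC)c1 | intermediate (not isolated)
29 | racemic 3-(ABC aryloxy)-4-[(Z)-1-ethoxy-2-(EF aryloxy)ethenyl]cyclobut-2-en-1-one (2-vinylcyclobutenone) | O=C1C=C(Oc2c(OC)c(OC)c(OC)cc2Oc2c(OC)cc(Oc3c(OC)cc(OC)cc3OC)cc2OC)C1/C(OCC)=C/Oc1cc(OC)c(OC)c(OC)c1Oc1cc(OC)c(OC)c(OC)c1 | intermediate (not isolated)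
30 | 3-(ABC aryloxy)-5-ethoxy-6-(EF aryloxy)hexa-1,3,5-trien-1-one (dienylketene, ketene chain and ethoxyvinyl group cis on the central double bond) | O=C=C/C(Oc1c(OC)c(OC)c(OC)cc1Oc1c(OC)cc(Oc2c(OC)cc(OC)cc2OC)cc1OC)=C\C(OCC)=C\Oc1cc(OC)c(OC)c(OC)c1Oc1cc(OC)c(OC)c(OC)c1 | intermediate (not isolated)
31 | racemic 3-(ABC aryloxy)-5-ethoxy-6-(EF aryloxy)cyclohexa-2,4-dien-1-one | O=C1C=C(Oc2c(OC)c(OC)c(OC)cc2Oc2c(OC)cc(Oc3c(OC)cc(OC)cc3OC)cc2OC)C=C(OCC)C1Oc1cc(OC)c(OC)c(OC)c1Oc1cc(OC)c(OC)c(OC)c1 | intermediate (not isolated)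
32 | 3-ethoxy-5-{6-[2,6-dimethoxy-4-(2,4,6-trimethoxyphenoxy)phenoxy]-2,3,4-trimethoxyphenoxy}-2-[3,4,5-trimethoxy-2-(3,4,5-trimethoxyphenoxy)phenoxy]phenol (hexamer, D3 hydroxyl, D5 ethoxyl) | CCOc1cc(Oc2c(OC)c(OC)c(OC)cc2Oc2c(OC)cc(Oc3c(OC)cc(OC)cc3OC)cc2OC)cc(O)c1Oc1cc(OC)c(OC)c(OC)c1Oc1cc(OC)c(OC)c(OC)c1 | intermediate
33 | CNP0114537.0, 5-{6-[2,6-dihydroxy-4-(2,4,6-trihydroxyphenoxy)phenoxy]-2,3,4-trihydroxyphenoxy}-2-[3,4,5-trihydroxy-2-(3,4,5-trihydroxyphenoxy)phenoxy]benzene-1,3-diol | Oc1cc(O)c(Oc2cc(O)c(Oc3cc(O)c(O)c(O)c3Oc3cc(O)c(Oc4cc(O)c(O)c(O)c4Oc4cc(O)c(O)c(O)c4)c(O)c3)c(O)c2)c(O)c1 | target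

Total step count: 13. Longest linear sequence: 8 steps (1, 2, 4, 5, 6, 7, 12, 13).

Steps most likely to fail

Step 12 (the step that bears the label). The vinylketene may be consumed by self-condensation or by acylating the product phenol before the slower cycloaddition to the ynol ether. The crowded 2-vinylcyclobutenone may not reopen cleanly, and the ynol ether may oligomerise at the temperature needed. The fallback builds ring D from a preformed arene by the coupling and oxidation chemistry already used in steps 1 to 5. It sets out from ABC phenol 11, which is coupled with bromoaldehyde 2 under the conditions of step 1 to give the tetramer aldehyde F1. Baeyer–Villiger oxidation and methanolysis as in step 2 should give the tetramer phenol F2, a 2,6-dimethoxyphenol of the same kind as 5. Coupling of F2 with bromoaldehyde 8 as in step 4 gives the pentamer aldehyde F3, which is oxidised as in step 5 to the pentamer phenol F4. Coupling of F4 with 5-bromo-1,2,3-trimethoxybenzene 6 under the same copper conditions gives the hexadeca-O-methyl hexamer F5, and BBr3 as in step 13 brings the route back at target 33. The price is six steps from 11 and three consecutive couplings of hindered phenols of growing size.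

Step 11. The aryloxyketene may oligomerise, or acylate the activated E2 position, faster than it adds to the only moderately nucleophilic ethoxyacetylene. The fallback sets out from acid 23 and generates 25 and 26 as before, but traps the ketene with the far more nucleophilic 1,1-diethoxyethene to give the racemic 3,3-diethoxycyclobutanone F6. Elimination of ethanol toward the unsubstituted ring methylene (basic alumina or Et3N, rt) then brings the route back at cyclobutenone 27. The regioisomeric enone, should the elimination also run toward the aryloxy-bearing carbon, would be removed by chromatography.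

Step 7. The terminal aryl ethynyl ether may be lost through hydration or oligomerisation during work-up and handling. The fallback sets out from dichlorovinyl ether 13, runs the same lithiation, and quenches acetylide 15 with Me3SiCl to give the trimethylsilylethynyl ether F7, which should survive chromatography and storage. Cleavage of the carbon–silicon bond with K2CO3 in MeOH at 0 °C directly before the annulation brings the route back at ynol ether 16.

Further compounds
F1 | step 12 | 4-{6-[2,6-dimethoxy-4-(2,4,6-trimethoxyphenoxy)phenoxy]-2,3,4-trimethoxyphenoxy}-2,6-dimethoxybenzaldehyde (tetramer aldehyde) | O=Cc1c(OC)cc(Oc2c(OC)c(OC)c(OC)cc2Oc2c(OC)cc(Oc3c(OC)cc(OC)cc3OC)cc2OC)cc1OC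
F2 | step 12 | 4-{6-[2,6-dimethoxy-4-(2,4,6-trimethoxyphenoxy)phenoxy]-2,3,4-trimethoxyphenoxy}-2,6-dimethoxyphenol (tetramer phenol) | Oc1c(OC)cc(Oc2c(OC)c(OC)c(OC)cc2Oc2c(OC)cc(Oc3c(OC)cc(OC)cc3OC)cc2OC)cc1OC
F3 | step 12 | 2,3,4-trimethoxy-6-(tetramer aryloxy)benzaldehyde (pentamer aldehyde, formyl group on E6) | O=Cc1c(OC)c(OC)c(OC)cc1Oc1c(OC)cc(Oc2c(OC)c(OC)c(OC)cc2Oc2c(OC)cc(Oc3c(OC)cc(OC)cc3OC)cc2OC)cc1OC
F4 | step 12 | 2,3,4-trimethoxy-6-(tetramer aryloxy)phenol (pentamer phenol, free E6 hydroxyl) | Oc1c(OC)c(OC)c(OC)cc1Oc1c(OC)cc(Oc2c(OC)c(OC)c(OC)cc2Oc2c(OC)cc(Oc3c(OC)cc(OC)cc3OC)cc2OC)cc1OC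
F5 | step 12 | hexadeca-O-methyl ether of 33 | COc1cc(Oc2c(OC)c(OC)c(OC)cc2Oc2c(OC)cc(Oc3c(OC)c(OC)c(OC)cc3Oc3c(OC)cc(Oc4c(OC)cc(OC)cc4OC)cc3OC)cc2OC)cc(OC)c1OC
F6 | step 11 | racemic 3,3-diethoxy-2-[3,4,5-trimethoxy-2-(3,4,5-trimethoxyphenoxy)phenoxy]cyclobutan-1-one | CCOC1(OCC)CC(=O)C1Oc1cc(OC)c(OC)c(OC)c1Oc1cc(OC)c(OC)c(OC)c1
F7 | step 7 | trimethylsilylethynyl ether of 11 | C[Si](C)(C)C#COc1c(OC)c(OC)c(OC)cc1Oc1c(OC)cc(Oc2c(OC)cc(OC)cc2OC)cc1OC
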